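**Plan** (atom labels follow labdane numbering: C4 carries CO2Me, C10 the angular methyl, C9 the side chain, C8 the vinylic methyl)
Retrosynthesis cuts, in order: the acetate at O15 and the C9–C11 bond (enol triflate plus side-chain borane); the C4–CH3 and C8–CH3 bonds together with C5–H (one reductive double methylation); the C1–C10 bond (ring A); the C4–C5 bond to ring B.
Forward: ring B is bought as 2-methylcyclohexane-1,3-dione; C4 with its ester and a 3-bromopropyl arm is attached at C5; ring A is closed by C1–C10; C5–H, C4–CH3 and C8–CH3 follow in one flask; the side chain is joined last at C9.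
Enabling feature: C9(=O)–C10(CH3)=C5–C4H(CO2Me) of ring B is a vinylogous β-keto ester; its anion can be C-alkylated by an arm on C4 only at C10, and C5 stays sp2, so the trans ring fusion can be set afterwards.
Stereochemistry: C10 from a chiral ammonium ion pair in the ring closure; C5 and C4 by relay from the C10 methyl in the Li/NH3 reductive methylation; the 13E alkene from (E)-3-methylpent-2-en-4-yn-1-ol; the C8=C9 position from a regiospecific enol triflate.

Key step: step 3

Remark: compounds 3 and 13 are taken as purchased; the C8 epimers of 10 are carried on as the mixture because C8 becomes sp2 in step 5.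

Step 1
Reactants: 1 2-methylcyclohexane-1,3-dione
Product: 2 3-ethoxy-2-methylcyclohex-2-en-1-one
Conditions: EtOH, p-TsOH (cat.), toluene, reflux, azeotropic removal of water
Reagents that add atoms: ethanol, CCO
Why: Acid-catalysed enol etherification of the cyclic 1,3-dione gives the vinylogous ester, which leaves one carbonyl (the future C5) open to a single 1,2-addition.

Step 2
Reactants: 2 3-ethoxy-2-methylcyclohex-2-en-1-one; 3 methyl 5-bromopentanoate
Product: 6 methyl 5-bromo-2-(2-methyl-3-oxocyclohex-1-en-1-yl)pentanoate, via ester lithium enolate 4 (not isolated), via lithium alkoxide adduct 5 (not isolated)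
Conditions: LiN(i-Pr)2, THF, −78 °C, 3; then 2, −78 → −30 °C; then 2 M HCl, 0 °C → rt
Reagents that add atoms: water, O
Why: Stork–Danheiser sequence: 1,2-addition of the ester enolate to the vinylogous ester and acid-induced loss of water and ethanol transpose the enone, so C4 becomes bonded to C5 and the C9 ketone is unmasked; C4 is left racemic because step 3 erases it.

Step 3
Reactants: 6 methyl 5-bromo-2-(2-methyl-3-oxocyclohex-1-en-1-yl)pentanoate
Product: 7 methyl (4aS)-4a-methyl-5-oxo-2,3,4,4a,5,6,7,8-octahydronaphthalene-1-carboxylate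
Conditions: O-allyl-N-(9-anthracenylmethyl)cinchoninium or -cinchonidinium bromide (10 mol %; the pseudoenantiomer that gives 7), CsOH·H2O, toluene/CH2Cl2 (7:3), 0.02 M, −40 °C
Reagents that add atoms: none
Why: Proposed new method: CsOH removes the doubly activated C4–H of 6 at the solid–liquid interface, and the resulting trienolate (O–C9=C10–C5=C4–CO2Me), held as a tight ion pair by the chiral ammonium cation, displaces bromide from C1 through its α-carbon C10 in an intramolecular SN2 reaction. The closest known reaction types are the racemic C-alkylation of Hagemann's ester at the carbon α to the ketone and the chiral phase-transfer α-alkylation of cyclic β-keto esters and 2-arylcyclohexanones to α-quaternary ketones, both intermolecular; the intramolecular vinylogous case is untested. Ring A closes in the 6-(enolexo)-exo-tet mode, with the C9=C10 enolate bond outside and the C4=C5 bond inside the new ring. C10 is the only stereocenter formed and its configuration is set by the catalyst, whose anthracenylmethyl and quinoline groups should cover one face of the ring B enolate so that the arm on C4 closes from the open face; the pseudoenantiomer is chosen to give (S). The step needs C-alkylation at C10 and not O-alkylation through the ester oxygen, which is the only other six-membered closure (C4 would give a cyclobutane, the ketone oxygen an eight-membered ring); the soft bromide, the non-polar medium and the large HOMO coefficient at C10 of this anion type favour carbon. The arm can reach the C10 π-lobe because A(1,3) strain between C3H2 and the C10 methyl already twists the C4=C5 unit out of the enolate plane, and since C5 stays sp2 no ring-fusion configuration is fixed yet.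

Step 4
Reactants: 7 methyl (4aS)-4a-methyl-5-oxo-2,3,4,4a,5,6,7,8-octahydronaphthalene-1-carboxylate
Product: 10 methyl (1S,4aS,6RS,8aR)-1,4a,6-trimethyl-5-oxodecahydronaphthalene-1-carboxylate, via ketone lithium enolate 8 (not isolated), via dilithium bis-enolate 9 (not isolated)
Conditions: LiN(i-Pr)2 (1.1 equiv), THF, −78 °C; then Li (2.5 equiv), NH3(l)/THF, t-BuOH (1 equiv), −78 °C; isoprene; then MeI (excess), −78 → −33 °C
Reagents that add atoms: iodomethane, CI
Why: The C9 ketone is first masked as its enolate, which resists Li/NH3; the enoate is then reduced (reductive alkylation of an α,β-unsaturated ester) with axial protonation of C5 anti to the C10 methyl to give the trans ring fusion, and MeI alkylates both enolates, the C4 ester enolate from the equatorial α-face opposite the axial C10 methyl (CO2Me axial, cis to C10–CH3) and the ketone enolate at C8 (configuration immaterial).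

Step 5
Reactants: 10 methyl (1S,4aS,6RS,8aR)-1,4a,6-trimethyl-5-oxodecahydronaphthalene-1-carboxylate
Product: 12 methyl (1S,4aS,8aR)-1,4a,6-trimethyl-5-(trifluoromethanesulfonyloxy)-1,2,3,4,4a,7,8,8a-octahydronaphthalene-1-carboxylate, via potassium enolate 11 (not isolated)
Conditions: KN(SiMe3)2, THF, −78 → 0 °C; then PhNTf2, −78 °C → rt
Reagents that add atoms: N-phenylbis(trifluoromethanesulfonimide), O=S(=O)(N(c1ccccc1)S(=O)(=O)C(F)(F)F)C(F)(F)F
Why: C8–H is the only enolisable position of the ketone (C10 is quaternary), so enolate O-triflation gives the tetrasubstituted C8=C9 enol triflate regiospecifically, as with 2,2,6-trimethylcyclohexanone; the non-enolisable C4 ester is inert.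

Step 6
Reactants: 13 (E)-3-methylpent-2-en-4-yn-1-ol
Product: 14 (E)-tert-butyldimethyl[(3-methylpent-2-en-4-yn-1-yl)oxy]silane
Conditions: TBSCl, imidazole, CH2Cl2, 0 °C → rt
Reagents that add atoms: tert-butyldimethylsilyl chloride, CC(C)(C)[Si](C)(C)Cl
Why: Standard silylation of the primary allylic alcohol; unlike an allylic acetate, the silyl ether is inert to zerovalent palladium in step 8.

Step 7
Reactants: 14 (E)-tert-butyldimethyl[(3-methylpent-2-en-4-yn-1-yl)oxy]silane
Product: 15 (E)-tert-butyldimethyl[(3-methylpenta-2,4-dien-1-yl)oxy]silane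
Conditions: H2 (1 atm), Pd/CaCO3 poisoned with Pb(OAc)2, quinoline, hexane, rt, stopped after one equivalent of H2
Reagents that add atoms: none
Why: Semihydrogenation of the terminal alkyne over poisoned palladium should stop at the vinyl group and leave the E trisubstituted alkene untouched.

Step 8
Reactants: 12 methyl (1S,4aS,8aR)-1,4a,6-trimethyl-5-(trifluoromethanesulfonyloxy)-1,2,3,4,4a,7,8,8a-octahydronaphthalene-1-carboxylate; 15 (E)-tert-butyldimethyl[(3-methylpenta-2,4-dien-1-yl)oxy]silane
Product: 17 methyl (1S,4aS,8aR)-5-[(3E)-5-(tert-butyldimethylsilyloxy)-3-methylpent-3-en-1-yl]-1,4a,6-trimethyl-1,2,3,4,4a,7,8,8a-octahydronaphthalene-1-carboxylate, via B-alkyl-9-BBN adduct 16 (not isolated)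
Conditions: 15, 9-BBN dimer, THF, 0 °C → rt; then 12, PdCl2(dppf) (5 mol %), AsPh3, Cs2CO3, DMF/H2O, 50 °C
Reagents that add atoms: none
Why: 9-BBN should hydroborate only the monosubstituted terminal alkene of the diene (anti-Markovnikov), and B-alkyl Suzuki–Miyaura coupling with the enol triflate forms C9–C11 with retention of both alkene positions and geometries, by analogy with couplings of hindered 2,6,6-trimethylcyclohexenyl triflates.

Step 9
Reactants: 17 methyl (1S,4aS,8aR)-5-[(3E)-5-(tert-butyldimethylsilyloxy)-3-methylpent-3-en-1-yl]-1,4a,6-trimethyl-1,2,3,4,4a,7,8,8a-octahydronaphthalene-1-carboxylate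
Product: 19 methyl (1S,4aS,8aR)-5-[(3E)-5-acetoxy-3-methylpent-3-en-1-yl]-1,4a,6-trimethyl-1,2,3,4,4a,7,8,8a-octahydronaphthalene-1-carboxylate, via allylic alcohol 18 (not isolated)
Conditions: Bu4NF, THF, 0 °C → rt; then Ac2O, Et3N, DMAP (cat.), rt
Reagents that add atoms: acetic anhydride, CC(=O)OC(C)=O
Why: Fluoride removes the silyl group and the primary allylic alcohol is acetylated in the same flask; the hindered axial C4 methyl ester and both alkenes should be untouched.

**Compound list**
1 | 2-methylcyclohexane-1,3-dione | CC1C(=O)CCCC1=O | starting material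
2 | 3-ethoxy-2-methylcyclohex-2-en-1-one | CCOC1=C(C)C(=O)CCC1 | intermediate
3 | methyl 5-bromopentanoate | COC(=O)CCCCBr | starting material
4 | lithium enolate of 3 (formed in the flask, not isolated) | [Li+].COC([O-])=CCCCBr | intermediate
5 | lithium 1-(5-bromo-1-methoxy-1-oxopentan-2-yl)-3-ethoxy-2-methylcyclohex-2-en-1-olate (not isolated) | [Li+].COC(=O)C(CCCBr)C1([O-])CCCC(OCC)=C1C | intermediate
6 | methyl 5-bromo-2-(2-methyl-3-oxocyclohex-1-en-1-yl)pentanoate (racemic at C2) | COC(=O)C(CCCBr)C1=C(C)C(=O)CCC1 | intermediate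
7 | methyl (4aS)-4a-methyl-5-oxo-2,3,4,4a,5,6,7,8-octahydronaphthalene-1-carboxylate | COC(=O)C1=C2CCCC(=O)[C@@]2(C)CCC1 | intermediate
8 | lithium enolate of 7 at the ketone, C5=C6 enolate in naphthalene numbering (not isolated) | [Li+].COC(=O)C1=C2CCC=C([O-])[C@@]2(C)CCC1 | intermediate
9 | dilithium bis-enolate, trans-fused, ketone enolate plus exocyclic ester enolate (not isolated) | [Li+].[Li+].COC([O-])=C1CCC[C@]2(C)C([O-])=CCC[C@@H]12 | intermediate
10 | methyl (1S,4aS,6RS,8aR)-1,4a,6-trimethyl-5-oxodecahydronaphthalene-1-carboxylate | COC(=O)[C@@]1(C)CCC[C@]2(C)C(=O)C(C)CC[C@@H]12 | intermediate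
11 | potassium enolate of 10 (not isolated) | [K+].COC(=O)[C@@]1(C)CCC[C@]2(C)C([O-])=C(C)CC[C@@H]12 | intermediate
12 | methyl (1S,4aS,8aR)-1,4a,6-trimethyl-5-(trifluoromethanesulfonyloxy)-1,2,3,4,4a,7,8,8a-octahydronaphthalene-1-carboxylate | COC(=O)[C@@]1(C)CCC[C@]2(C)C(OS(=O)(=O)C(F)(F)F)=C(C)CC[C@@H]12 | intermediate
13 | (E)-3-methylpent-2-en-4-yn-1-ol | C#C/C(C)=C/CO | starting material
14 | (E)-tert-butyldimethyl[(3-methylpent-2-en-4-yn-1-yl)oxy]silane | C#C/C(C)=C/CO[Si](C)(C)C(C)(C)C | intermediate
15 | (E)-tert-butyldimethyl[(3-methylpenta-2,4-dien-1-yl)oxy]silane | C=C/C(C)=C/CO[Si](C)(C)C(C)(C)C | intermediate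
16 | 9-[(3E)-5-(tert-butyldimethylsilyloxy)-3-methylpent-3-en-1-yl]-9-borabicyclo[3.3.1]nonane (not isolated) | CC(C)(C)[Si](C)(C)OC/C=C(C)/CCB1C2CCCC1CCC2 | intermediate
17 | methyl (1S,4aS,8aR)-5-[(3E)-5-(tert-butyldimethylsilyloxy)-3-methylpent-3-en-1-yl]-1,4a,6-trimethyl-1,2,3,4,4a,7,8,8a-octahydronaphthalene-1-carboxylate | COC(=O)[C@@]1(C)CCC[C@]2(C)C(CC/C(C)=C/CO[Si](C)(C)C(C)(C)C)=C(C)CC[C@@H]12 | intermediate
18 | methyl (1S,4aS,8aR)-5-[(3E)-5-hydroxy-3-methylpent-3-en-1-yl]-1,4a,6-trimethyl-1,2,3,4,4a,7,8,8a-octahydronaphthalene-1-carboxylate (not isolated) | COC(=O)[C@@]1(C)CCC[C@]2(C)C(CC/C(C)=C/CO)=C(C)CC[C@@H]12 | intermediate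
19 | methyl (1S,4aS,8aR)-5-[(3E)-5-acetoxy-3-methylpent-3-en-1-yl]-1,4a,6-trimethyl-1,2,3,4,4a,7,8,8a-octahydronaphthalene-1-carboxylate | COC(=O)[C@@]1(C)CCC[C@]2(C)C(CC/C(C)=C/COC(C)=O)=C(C)CC[C@@H]12 | target

Total step count: 9. Longest linear sequence: 7 steps (steps 1, 2, 3, 4, 5, 8, 9); steps 6 and 7 prepare the side chain.

**Steps most likely to fail**

Step 3. The ion pair may discriminate the two faces of the ring B enolate poorly, or the anion may close through the ester oxygen instead of C10. Fallback, setting out from 6 and returning at 7: 6 would be cyclised without a chiral catalyst by the established Hagemann-ester-type α-alkylation (KOt-Bu, t-BuOH/THF, 0 °C) to racemic methyl 4a-methyl-5-oxo-2,3,4,4a,5,6,7,8-octahydronaphthalene-1-carboxylate F1. The enantiomers of F1 would then be separated by preparative chromatography on a chiral stationary phase (cellulose tris(3,5-dimethylphenylcarbamate)), and the (4aS) enantiomer is 7.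

Step 4. Incomplete masking of the ketone would allow over-reduction at C9, and proton exchange between the enolates would allow over-methylation at C8. Fallback, setting out from 7 and returning at 10: the ketone would be reduced first (NaBH4, MeOH, 0 °C) to methyl (4aS)-5-hydroxy-4a-methyl-2,3,4,4a,5,6,7,8-octahydronaphthalene-1-carboxylate F2. Reductive methylation of the enoate alone (Li, NH3/THF, −78 °C; MeI) would give methyl (1S,4aS,8aR)-5-hydroxy-1,4a-dimethyldecahydronaphthalene-1-carboxylate F3. Oxidation with DMP in CH2Cl2 would give methyl (1S,4aS,8aR)-1,4a-dimethyl-5-oxodecahydronaphthalene-1-carboxylate F4, and separate kinetic methylation at C8 (LiN(i-Pr)2, THF, −78 °C; MeI) would give 10.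

Step 2. The 1,2-addition of the α-branched ester enolate to the deactivated, 2-methyl-substituted vinylogous ester is slow and reversible, so retro-addition, enolisation of 2 and ester self-condensation may take over. Fallback, setting out from 1 and returning at 6: 1 would be converted (Tf2O, pyridine, CH2Cl2, −78 → 0 °C) into 2-methyl-3-oxocyclohex-1-en-1-yl trifluoromethanesulfonate F5. Purchased methyl 2,5-dibromopentanoate (COC(=O)C(Br)CCCBr) would be treated with Zn dust in THF to give the Reformatsky reagent bromo(5-bromo-1-methoxy-1-oxopentan-2-yl)zinc F6. Coupling of F5 with F6 under Pd(PPh3)4 catalysis (THF, 50 °C; Negishi-type coupling of a zinc ester enolate) would form the C4–C5 bond and give 6 directly.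

**Further compounds**
F1 | step 3 | racemic methyl 4a-methyl-5-oxo-2,3,4,4a,5,6,7,8-octahydronaphthalene-1-carboxylate | COC(=O)C1=C2CCCC(=O)C2(C)CCC1
F2 | step 4 | methyl (4aS)-5-hydroxy-4a-methyl-2,3,4,4a,5,6,7,8-octahydronaphthalene-1-carboxylate (C5 epimers) | COC(=O)C1=C2CCCC(O)[C@@]2(C)CCC1
F3 | step 4 | methyl (1S,4aS,8aR)-5-hydroxy-1,4a-dimethyldecahydronaphthalene-1-carboxylate (C5 epimers) | COC(=O)[C@@]1(C)CCC[C@]2(C)C(O)CCC[C@@H]12
F4 | step 4 | methyl (1S,4aS,8aR)-1,4a-dimethyl-5-oxodecahydronaphthalene-1-carboxylate | COC(=O)[C@@]1(C)CCC[C@]2(C)C(=O)CCC[C@@H]12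
F5 | step 2 | 2-methyl-3-oxocyclohex-1-en-1-yl trifluoromethanesulfonate | CC1=C(OS(=O)(=O)C(F)(F)F)CCCC1=O
F6 | step 2 | bromo(5-bromo-1-methoxy-1-oxopentan-2-yl)zinc | COC(=O)C(CCCBr)[Zn]Br
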